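Both prenyl groups are traced back to allyl groups that start out on oxygen. C6 and C8 of ring A each sit ortho to a phenolic oxygen (O5 on C5, O7 on C7), so the C6–CH2 and C8–CH2 bonds are disconnected to the 5-O- and 7-O-allyl ethers of a flavonol. A single thermolysis moves both allyl groups from oxygen to carbon by [3,3] shifts and releases the 5- and 7-hydroxyls. The precursor is the 5,7-bis(allyloxy)flavonol carrying the finished 2,2-dimethylchromen-7-yl ring B and a free 3-hydroxyl, which is created only after the allylation, so no 3-O protecting group and no closing acid treatment are needed. Cross-metathesis then turns allyl into prenyl.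

Key step: step 6

Assumption: the target is taken exactly as drawn, an achiral flavonol whose ring B is a 2,2-dimethyl-2H-chromen-7-yl unit (chromene oxygen on C3', chromene C4 on C4'); 1-(2,4,6-trihydroxyphenyl)ethanone is bought (dried if supplied as the monohydrate) instead of being made from phloroglucinol.

Step 1
Reactants: 1 4-bromo-2-hydroxybenzaldehyde; 2 2-methylprop-1-enylmagnesium bromide
Product: 4 7-bromo-2,2-dimethyl-2H-chromene, via allylic benzylic diol 3 (not isolated)
Conditions: 2 (2.5 equiv), THF, 0 °C to rt; aq NH4Cl; then PPTS (cat.), toluene, 80 °C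
Reagents that add atoms: none
Why: Grignard 1,2-addition to the aldehyde (one equivalent is spent on the phenol, the aryl bromide is inert at 0 °C) should give the ortho-hydroxybenzylic allylic alcohol 3, which loses water under mild acid to an ortho-quinone methide whose oxa-6π electrocyclization closes the 2,2-dimethylpyran ring; the carbinol stereocentre of 3 is racemic and disappears in the dehydration.

Step 2
Reactants: 4 7-bromo-2,2-dimethyl-2H-chromene
Product: 6 2,2-dimethyl-2H-chromene-7-carbaldehyde, via aryllithium 5 (not isolated)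
Conditions: n-BuLi (1.1 equiv), THF, −78 °C; DMF, −78 °C to 0 °C; aq NH4Cl
Reagents that add atoms: N,N-dimethylformamide, CN(C)C=O
Why: Bromine–lithium exchange at −78 °C is much faster than any addition of n-BuLi to the styrene-type alkene, and the aryllithium is formylated by DMF (Bouveault aldehyde synthesis).

Step 3
Reactants: 7 1-(2,4,6-trihydroxyphenyl)ethanone; 8 allyl bromide
Product: 9 1-[2-hydroxy-4,6-bis(allyloxy)phenyl]ethanone
Conditions: 8 (2.1 equiv), K2CO3 (2.2 equiv), acetone, reflux
Reagents that add atoms: none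
Why: Williamson ether synthesis in which the 4-hydroxyl and one of the two equivalent ortho hydroxyls are alkylated, while the remaining ortho hydroxyl, hydrogen-bonded to the ketone, is the least nucleophilic and should stay free with two equivalents of halide.

Step 4
Reactants: 9 1-[2-hydroxy-4,6-bis(allyloxy)phenyl]ethanone; 6 2,2-dimethyl-2H-chromene-7-carbaldehyde
Product: 10 (E)-1-[2-hydroxy-4,6-bis(allyloxy)phenyl]-3-(2,2-dimethyl-2H-chromen-7-yl)prop-2-en-1-one
Conditions: KOH (50% aq), EtOH, rt; then cold dilute HCl to pH 5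
Reagents that add atoms: none
Why: Claisen–Schmidt condensation of a methyl ketone with a non-enolisable aryl aldehyde, in which dehydration of the aldol gives the conjugated E-enone as the thermodynamic product; allyl aryl ethers and the chromene are stable to aqueous-alcoholic KOH at room temperature.

Step 5
Reactants: 10 (E)-1-[2-hydroxy-4,6-bis(allyloxy)phenyl]-3-(2,2-dimethyl-2H-chromen-7-yl)prop-2-en-1-one
Product: 12 5,7-bis(allyloxy)-3-hydroxy-2-(2,2-dimethyl-2H-chromen-7-yl)-4H-chromen-4-one, via trans-dihydroflavonol 11 (not isolated)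
Conditions: 30% aq H2O2, 2 M aq NaOH, MeOH–THF, 0 °C to rt; then AcOH
Reagents that add atoms: hydrogen peroxide, OO
Why: Algar–Flynn–Oyamada reaction, in which the nucleophilic oxidant attacks only the electron-poor enone (the allyl and chromene alkenes are inert to alkaline H2O2), the 2'-phenoxide closes ring C to the dihydroflavonol 11 and further oxidation gives the flavonol, so the two transient stereocentres of 11 are erased.

Step 6
Reactants: 12 5,7-bis(allyloxy)-3-hydroxy-2-(2,2-dimethyl-2H-chromen-7-yl)-4H-chromen-4-one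
Product: 14 6,8-diallyl-3,5,7-trihydroxy-2-(2,2-dimethyl-2H-chromen-7-yl)-4H-chromen-4-one, via 6-allyl-7-allyloxy mono-rearranged flavonol 13 (not isolated)
Conditions: N,N-diethylaniline (degassed), 200–210 °C, sealed tube, Ar
Reagents that add atoms: none
Why: Each allyl aryl ether undergoes a concerted suprafacial [3,3] sigmatropic shift through a chair-like transition state to an ortho-allyl cyclohexadienone that enolises to the phenol, which is the aromatic Claisen rearrangement long used on flavone allyl ethers in hot N,N-dialkylanilines. The 5-O-allyl group can reach only C6, because its other ortho position is the ring-fusion carbon C4a, and this gives 13; the 7-O-allyl group then finds C8 as its one free ortho site. Should the 7-O-allyl group move first (to C8 or to C6), the 5-O-allyl group goes to C6 directly or, where C6 is already filled, through a 6,6-diallyl dienone followed by a Cope shift to C8 (para-Claisen relay), so every order ends at 14. This convergence holds because an unsubstituted allyl group is the same after one or two allylic inversions, which is the reason for migrating allyl groups here instead of prenyl groups. No ring is closed and no stereocentre is formed; the only selectivity in play is C6 against C8 for each group, and the convergence removes it, while O3 bears hydrogen, not an allyl group, so nothing can be delivered to C2. The basic, oxygen-free medium should keep the freed ortho-allylphenols from closing to dihydrobenzofurans and protect the flavonol and the chromene, which itself is a thermally robust ring of the kind routinely formed at these temperatures.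

Step 7
Reactants: 14 6,8-diallyl-3,5,7-trihydroxy-2-(2,2-dimethyl-2H-chromen-7-yl)-4H-chromen-4-one; 15 2-methylbut-2-ene
Product: 16 target
Conditions: second-generation Grubbs catalyst RuCl2(=CHPh)(PCy3)(H2IMes) (5–10 mol %), 15 (large excess, co-solvent), CH2Cl2, 40 °C, sealed tube, Ar
Reagents that add atoms: none
Why: Olefin cross-metathesis in which each terminal allyl group exchanges its CH2 terminus for the isopropylidene unit of 2-methylbut-2-ene with loss of propene, giving trisubstituted prenyl alkenes that do not re-enter the cycle, while the chromene alkene (cyclic, conjugated, next to a quaternary carbon) should not be opened and free phenols are tolerated by the catalyst.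

Compound list
1 | 4-bromo-2-hydroxybenzaldehyde | O=Cc1ccc(Br)cc1O | starting material
2 | 2-methylprop-1-enylmagnesium bromide (THF solution) | CC(C)=C[Mg]Br | starting material
3 | 5-bromo-2-(1-hydroxy-3-methylbut-2-en-1-yl)phenol (racemic, not isolated) | CC(C)=CC(O)c1ccc(Br)cc1O | intermediate
4 | 7-bromo-2,2-dimethyl-2H-chromene | CC1(C)C=Cc2ccc(Br)cc2O1 | intermediate
5 | (2,2-dimethyl-2H-chromen-7-yl)lithium (not isolated) | [Li]c1ccc2C=CC(C)(C)Oc2c1 | intermediate
6 | 2,2-dimethyl-2H-chromene-7-carbaldehyde | O=Cc1ccc2C=CC(C)(C)Oc2c1 | intermediate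
7 | 1-(2,4,6-trihydroxyphenyl)ethanone | CC(=O)c1c(O)cc(O)cc1O | starting material
8 | allyl bromide | C=CCBr | starting material
9 | 1-[2-hydroxy-4,6-bis(allyloxy)phenyl]ethanone | CC(=O)c1c(O)cc(OCC=C)cc1OCC=C | intermediate
10 | (E)-1-[2-hydroxy-4,6-bis(allyloxy)phenyl]-3-(2,2-dimethyl-2H-chromen-7-yl)prop-2-en-1-one | C=CCOc1cc(O)c(C(=O)/C=C/c2ccc3C=CC(C)(C)Oc3c2)c(OCC=C)c1 | intermediate
11 | trans-5,7-bis(allyloxy)-3-hydroxy-2-(2,2-dimethyl-2H-chromen-7-yl)chroman-4-one (racemic, (2R,3R) enantiomer drawn, not isolated) | C=CCOc1cc(OCC=C)c2C(=O)[C@H](O)[C@@H](c3ccc4c(c3)OC(C)(C)C=C4)Oc2c1 | intermediate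
12 | 5,7-bis(allyloxy)-3-hydroxy-2-(2,2-dimethyl-2H-chromen-7-yl)-4H-chromen-4-one | C=CCOc1cc(OCC=C)c2c(=O)c(O)c(-c3ccc4c(c3)OC(C)(C)C=C4)oc2c1 | intermediate
13 | 6-allyl-7-(allyloxy)-3,5-dihydroxy-2-(2,2-dimethyl-2H-chromen-7-yl)-4H-chromen-4-one (not isolated) | C=CCOc1cc2oc(-c3ccc4c(c3)OC(C)(C)C=C4)c(O)c(=O)c2c(O)c1CC=C | intermediate
14 | 6,8-diallyl-3,5,7-trihydroxy-2-(2,2-dimethyl-2H-chromen-7-yl)-4H-chromen-4-one | C=CCc1c(O)c(CC=C)c2oc(-c3ccc4c(c3)OC(C)(C)C=C4)c(O)c(=O)c2c1O | intermediate
15 | 2-methylbut-2-ene | CC=C(C)C | starting material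
16 | 3,5,7-trihydroxy-2-(2,2-dimethyl-2H-chromen-7-yl)-6,8-bis(3-methylbut-2-en-1-yl)-4H-chromen-4-one (achiral) | CC(C)=CCc1c(O)c(CC=C(C)C)c2oc(-c3ccc4c(c3)OC(C)(C)C=C4)c(O)c(=O)c2c1O | target

Total step count: 7. Longest linear sequence: 6 steps (steps 1, 2, 4, 5, 6, 7 from compound 1).

Steps most likely to fail

Step 6. The second migration may stall, the freed ortho-allylphenols may close thermally to 2-methyl-2,3-dihydrobenzofurans, or the free flavonol and the chromene may degrade at 200 °C. The fallback moves the double rearrangement to the small acetophenone; it sets out from 9 and comes back at 14. Heating 9 alone in N,N-diethylaniline at 200 °C should give 1-(3,5-diallyl-2,4,6-trihydroxyphenyl)ethanone F1 by the same convergent double shift. MOMCl and i-Pr2NEt in CH2Cl2 should cap the two non-chelated hydroxyls to give 1-[3,5-diallyl-2-hydroxy-4,6-bis(methoxymethoxy)phenyl]ethanone F2. Claisen–Schmidt condensation of F2 with aldehyde 6 (KOH, EtOH) should give (E)-1-[3,5-diallyl-2-hydroxy-4,6-bis(methoxymethoxy)phenyl]-3-(2,2-dimethyl-2H-chromen-7-yl)prop-2-en-1-one F3. Alkaline H2O2 should convert it into 6,8-diallyl-3-hydroxy-5,7-bis(methoxymethoxy)-2-(2,2-dimethyl-2H-chromen-7-yl)-4H-chromen-4-one F4. Dilute HCl in MeOH at 40 °C, harmless to terminal allyl groups, should then remove both MOM groups to arrive at 14.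

Step 5. The 6'-allyloxy group may divert the oxidative cyclisation towards five-membered ring closure (aurone formation) or leave it at the dihydroflavonol stage. The fallback builds the flavone first and oxygenates C3 afterwards; it sets out from 10 and comes back at 12. NaOAc in refluxing EtOH should isomerise 10 to racemic 5,7-bis(allyloxy)-2-(2,2-dimethyl-2H-chromen-7-yl)chroman-4-one F5. DDQ in refluxing dioxane should dehydrogenate it to 5,7-bis(allyloxy)-2-(2,2-dimethyl-2H-chromen-7-yl)-4H-chromen-4-one F6. Lithiation of C3 with LiN(i-Pr)2 in THF at −78 °C, trapping with B(OMe)3 and oxidation of the borate with H2O2/AcOH at 0 °C should return 12.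

Step 7. The catalyst may be tied up by the chelating hydroxy-ketone units, the ortho-allylphenol double bonds may migrate into conjugation, or the exchange may stop after one allyl group. The fallback masks all three hydroxyls for the metathesis; it sets out from 14 and comes back at 16. Ac2O and pyridine with catalytic DMAP should give 6,8-diallyl-2-(2,2-dimethyl-2H-chromen-7-yl)-4-oxo-4H-chromene-3,5,7-triyl triacetate F7. The same cross-metathesis with 15 should give 2-(2,2-dimethyl-2H-chromen-7-yl)-6,8-bis(3-methylbut-2-en-1-yl)-4-oxo-4H-chromene-3,5,7-triyl triacetate F8. K2CO3 in MeOH at rt under Ar should cleave the three acetates to give 16 without any acid.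

Further compounds
F1 | step 6 | 1-(3,5-diallyl-2,4,6-trihydroxyphenyl)ethanone | CC(=O)c1c(O)c(CC=C)c(O)c(CC=C)c1O
F2 | step 6 | 1-[3,5-diallyl-2-hydroxy-4,6-bis(methoxymethoxy)phenyl]ethanone | CC(=O)c1c(O)c(CC=C)c(OCOC)c(CC=C)c1OCOC
F3 | step 6 | (E)-1-[3,5-diallyl-2-hydroxy-4,6-bis(methoxymethoxy)phenyl]-3-(2,2-dimethyl-2H-chromen-7-yl)prop-2-en-1-one | COCOc1c(CC=C)c(O)c(C(=O)/C=C/c2ccc3C=CC(C)(C)Oc3c2)c(OCOC)c1CC=C
F4 | step 6 | 6,8-diallyl-3-hydroxy-5,7-bis(methoxymethoxy)-2-(2,2-dimethyl-2H-chromen-7-yl)-4H-chromen-4-one | C=CCc1c(OCOC)c(CC=C)c2oc(-c3ccc4c(c3)OC(C)(C)C=C4)c(O)c(=O)c2c1OCOC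
F5 | step 5 | 5,7-bis(allyloxy)-2-(2,2-dimethyl-2H-chromen-7-yl)chroman-4-one (racemic) | C=CCOc1cc(OCC=C)c2C(=O)CC(c3ccc4c(c3)OC(C)(C)C=C4)Oc2c1
F6 | step 5 | 5,7-bis(allyloxy)-2-(2,2-dimethyl-2H-chromen-7-yl)-4H-chromen-4-one | C=CCOc1cc(OCC=C)c2c(=O)cc(-c3ccc4c(c3)OC(C)(C)C=C4)oc2c1
F7 | step 7 | 6,8-diallyl-2-(2,2-dimethyl-2H-chromen-7-yl)-4-oxo-4H-chromene-3,5,7-triyl triacetate | C=CCc1c(OC(C)=O)c(CC=C)c2oc(-c3ccc4c(c3)OC(C)(C)C=C4)c(OC(C)=O)c(=O)c2c1OC(C)=O
F8 | step 7 | 2-(2,2-dimethyl-2H-chromen-7-yl)-6,8-bis(3-methylbut-2-en-1-yl)-4-oxo-4H-chromene-3,5,7-triyl triacetate | CC(C)=CCc1c(OC(C)=O)c(CC=C(C)C)c2oc(-c3ccc4c(c3)OC(C)(C)C=C4)c(OC(C)=O)c(=O)c2c1OC(C)=O
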